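**Retrosynthetic overview**

1. Target 14 ⇐ methyl ester 13 (saponification) ⇐ fluoro alcohol 12, by closing the O1–C8a bond of the dihydropyran ring through SNAr.
2. 12 ⇐ ketone 9 + enyne 6, by forming the C2–C1' bond: alkyne hydrozirconation, Zr→Zn exchange and titanium-catalysed asymmetric dienylation of the methyl ketone. This sets C2 (R) and the 1'E alkene.
3. Enabling feature: C2 of the dihydropyran ring is a fully substituted O-bearing carbon (O1, CH3, C3) bonded directly to sp2 C1' of an E-alkene, which is the retron of an (E)-alkenyl metal added to a methyl ketone. O1 sits para to the C6 carboxyl on the benzene ring, so the ring can be closed afterwards at the aryl carbon without breaking the C2–O bond.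
4. 9 ⇐ Heck reaction of methyl 3-bromo-4-fluorobenzoate with but-3-en-2-ol. 6 ⇐ dihydro-β-ionone via the terminal alkyne, Zr-catalysed methylalumination/iodination (sets 3'E) and Negishi ethynylation.
5. Ring order: the cyclohexene and benzene rings are bought; the dihydropyran ring is closed last (step 6).

Key step: step 5

Assumption: the bis(sulfonamide) diol–titanium catalyst is taken to discriminate the ketone faces sterically (2-arylethyl large, methyl small). The ligand antipode that delivers the dienyl group to the Si face of 9 is used, and the absolute configuration would be confirmed on the first batch.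

**Route**

Step 1
Reactants: 1 dihydro-β-ionone [4-(2,6,6-trimethylcyclohex-1-en-1-yl)butan-2-one]
Product: 3 2-(but-3-yn-1-yl)-1,3,3-trimethylcyclohex-1-ene, via enol phosphate 2 (not isolated)
Conditions: LDA (1.05 equiv), THF, −78 °C; ClP(O)(OEt)2, −78 °C → rt; then LDA (2.3 equiv), THF, −78 °C → rt; H2O
Reagents that add atoms: diethyl chlorophosphate, CCOP(=O)(Cl)OCC (its atoms stay in intermediate 2 only; none remain in 3)
Why: Methyl ketone to terminal alkyne conversion by kinetic deprotonation at the methyl group, O-phosphorylation and LDA-induced β-elimination of the enol phosphate; the tetrasubstituted ring alkene is inert.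

Step 2
Reactants: 3 2-(but-3-yn-1-yl)-1,3,3-trimethylcyclohex-1-ene
Product: 5 2-[(3E)-4-iodo-3-methylbut-3-en-1-yl]-1,3,3-trimethylcyclohex-1-ene, via alkenylalane 4 (not isolated)
Conditions: AlMe3 (2.5 equiv), Cp2ZrCl2 (0.25 equiv), CH2Cl2, 0 °C → rt; then I2, THF, −30 → 0 °C
Reagents that add atoms: trimethylaluminium, C[Al](C)C; iodine, II
Why: Zirconium-catalysed Negishi carboalumination adds CH3–Al syn across the terminal alkyne only, with Al on the terminal carbon, and iododealumination with retention should fix the (E)-trisubstituted alkene.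

Step 3
Reactants: 5 2-[(3E)-4-iodo-3-methylbut-3-en-1-yl]-1,3,3-trimethylcyclohex-1-ene
Product: 6 2-[(3E)-3-methylhex-3-en-5-yn-1-yl]-1,3,3-trimethylcyclohex-1-ene
Conditions: HC≡CMgBr, ZnBr2, THF, 0 °C; then 5, Pd(PPh3)4 (5 mol %), THF, rt
Reagents that add atoms: ethynylmagnesium bromide, C#C[Mg]Br
Why: Negishi cross-coupling of the alkenyl iodide with ethynylzinc bromide proceeds with retention of alkene geometry and should give the terminal enyne directly, without a silyl protecting group.

Step 4
Reactants: 7 methyl 3-bromo-4-fluorobenzoate; 8 but-3-en-2-ol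
Product: 9 methyl 4-fluoro-3-(3-oxobutyl)benzoate
Conditions: Pd(OAc)2 (3 mol %), Bu4NCl, NaHCO3, DMF, 90 °C
Reagents that add atoms: none
Why: Heck reaction of an aryl bromide with a secondary allylic alcohol: the aryl group adds to the terminal carbon and β-hydride elimination towards the carbinol C–H gives the enol and hence the β-aryl methyl ketone; bicarbonate leaves the aryl fluoride and ester untouched.

Step 5
Reactants: 6 2-[(3E)-3-methylhex-3-en-5-yn-1-yl]-1,3,3-trimethylcyclohex-1-ene; 9 methyl 4-fluoro-3-(3-oxobutyl)benzoate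
Product: 12 methyl 4-fluoro-3-[(3R,4E,6E)-3-hydroxy-3,7-dimethyl-9-(2,6,6-trimethylcyclohex-1-en-1-yl)nona-4,6-dien-1-yl]benzoate, via dienylzirconocene chloride 10 (not isolated), via dienyl(methyl)zinc 11 (not isolated)
Conditions: 6, Cp2Zr(H)Cl, CH2Cl2, rt; solvent exchange to toluene; Me2Zn, −78 °C; then C2-symmetric bis(sulfonamide) diol ligand (trans-1,2-diaminocyclohexane bis(2-exo-hydroxybornane-10-sulfonamide), 10 mol %), Ti(OiPr)4 (1.2 equiv), 9, toluene, rt; H2O work-up
Reagents that add atoms: Schwartz reagent, [H][Zr](Cl)(C1C=CC=C1)C1C=CC=C1 (gives the C5–H of 12; Zr stays in 10 only); dimethylzinc, C[Zn]C (Zn–CH3 stays in 11 only)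
Why: Syn-hydrozirconation of the terminal alkyne of 6 (Zr on the terminal carbon; the tri- and tetrasubstituted alkenes do not react) gives the (1E,3E)-dienylzirconocene 10, Zr→Zn exchange with Me2Zn gives dienyl(methyl)zinc 11, and the titanium complex of the bis(sulfonamide) diol transfers the dienyl group, in preference to methyl, to the ketone carbonyl of 9. The closest known reaction type is the catalytic asymmetric vinylation and dienylation of ketones with hydrozirconation-derived alkenylzinc reagents under bis(sulfonamide) diol–titanium catalysis. No ring is closed here; the step forms the C2–C1' bond and with it the whole carbon skeleton from two achiral fragments. The new stereocentre (C3 of the nonadienyl chain, later C2 of the chroman) is controlled by the chiral titanium catalyst, which must deliver the dienyl group to the Si face of the carbonyl (O > CH2CH2Ar > CH3) to give 3R; the 4E geometry follows from syn-hydrozirconation and stereoretentive transmetalation, and the 6E geometry is carried over from 6. The step needs chemoselectivity for the ketone over the methyl ester and aryl fluoride, which the low nucleophilicity of the alkenylzinc secures, and facial selectivity, for which the substrate offers only the size difference between CH3 and the 2-arylethyl arm, so it rests on the catalyst pocket and is the main risk.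

Step 6
Reactants: 12 methyl 4-fluoro-3-[(3R,4E,6E)-3-hydroxy-3,7-dimethyl-9-(2,6,6-trimethylcyclohex-1-en-1-yl)nona-4,6-dien-1-yl]benzoate
Product: 13 methyl (2R)-2-methyl-2-[(1E,3E)-4-methyl-6-(2,6,6-trimethylcyclohex-1-en-1-yl)hexa-1,3-dien-1-yl]-3,4-dihydro-2H-chromene-6-carboxylate
Conditions: NaH, DMF, 0 → 50 °C
Reagents that add atoms: none
Why: Intramolecular SNAr (addition–elimination through a Meisenheimer complex, 6-exo closure) of the tertiary alkoxide on the aryl fluoride activated by the para ester should close the dihydropyran ring; the C2–O bond is never broken, so the configuration at C2 is retained.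

Step 7
Reactants: 13 methyl (2R)-2-methyl-2-[(1E,3E)-4-methyl-6-(2,6,6-trimethylcyclohex-1-en-1-yl)hexa-1,3-dien-1-yl]-3,4-dihydro-2H-chromene-6-carboxylate
Product: 14 (2R)-2-methyl-2-[(1E,3E)-4-methyl-6-(2,6,6-trimethylcyclohex-1-en-1-yl)hexa-1,3-dien-1-yl]-3,4-dihydro-2H-chromene-6-carboxylic acid
Conditions: LiOH·H2O, THF/MeOH/H2O, 40 °C; then 1 M HCl to pH 4, 0 °C
Reagents that add atoms: lithium hydroxide, [Li+].[OH-] (hydroxide oxygen ends in the carboxyl group)
Why: Saponification of the methyl ester (acyl–oxygen cleavage) leaves the base-stable tertiary dienylic aryl ether untouched, and the cold, mildly acidic work-up should avoid ionisation of the C2–O bond.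

**Compound list**

1 | dihydro-β-ionone, 4-(2,6,6-trimethylcyclohex-1-en-1-yl)butan-2-one | CC(=O)CCC1=C(C)CCCC1(C)C | starting material
2 | diethyl 4-(2,6,6-trimethylcyclohex-1-en-1-yl)but-1-en-2-yl phosphate (enol phosphate) | C=C(CCC1=C(C)CCCC1(C)C)OP(=O)(OCC)OCC | intermediate
3 | 2-(but-3-yn-1-yl)-1,3,3-trimethylcyclohex-1-ene | C#CCCC1=C(C)CCCC1(C)C | intermediate
4 | dimethyl[(1E)-2-methyl-4-(2,6,6-trimethylcyclohex-1-en-1-yl)but-1-en-1-yl]alane | CC1=C(CC/C(C)=C/[Al](C)C)C(C)(C)CCC1 | intermediate
5 | 2-[(3E)-4-iodo-3-methylbut-3-en-1-yl]-1,3,3-trimethylcyclohex-1-ene | CC1=C(CC/C(C)=C/I)C(C)(C)CCC1 | intermediate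
6 | 2-[(3E)-3-methylhex-3-en-5-yn-1-yl]-1,3,3-trimethylcyclohex-1-ene | CC1=C(CC/C(C)=C/C#C)C(C)(C)CCC1 | intermediate
7 | methyl 3-bromo-4-fluorobenzoate | COC(=O)c1ccc(F)c(Br)c1 | starting material
8 | but-3-en-2-ol (racemic) | CC(O)C=C | starting material
9 | methyl 4-fluoro-3-(3-oxobutyl)benzoate | CC(=O)CCc1cc(C(=O)OC)ccc1F | intermediate
10 | chlorobis(cyclopentadienyl)[(1E,3E)-4-methyl-6-(2,6,6-trimethylcyclohex-1-en-1-yl)hexa-1,3-dien-1-yl]zirconium (Cp drawn σ-bonded) | CC1=C(CC/C(C)=C/C=C/[Zr](Cl)(C2C=CC=C2)C2C=CC=C2)C(C)(C)CCC1 | intermediate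
11 | methyl[(1E,3E)-4-methyl-6-(2,6,6-trimethylcyclohex-1-en-1-yl)hexa-1,3-dien-1-yl]zinc | CC1=C(CC/C(C)=C/C=C/[Zn]C)C(C)(C)CCC1 | intermediate
12 | methyl 4-fluoro-3-[(3R,4E,6E)-3-hydroxy-3,7-dimethyl-9-(2,6,6-trimethylcyclohex-1-en-1-yl)nona-4,6-dien-1-yl]benzoate | CC1=C(CC/C(C)=C/C=C/[C@@](O)(C)CCc2cc(C(=O)OC)ccc2F)C(C)(C)CCC1 | intermediate
13 | methyl (2R)-2-methyl-2-[(1E,3E)-4-methyl-6-(2,6,6-trimethylcyclohex-1-en-1-yl)hexa-1,3-dien-1-yl]-3,4-dihydro-2H-chromene-6-carboxylate | CC1=C(CC/C(C)=C/C=C/[C@@]2(C)CCc3cc(C(=O)OC)ccc3O2)C(C)(C)CCC1 | intermediate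
14 | (2R)-2-methyl-2-[(1E,3E)-4-methyl-6-(2,6,6-trimethylcyclohex-1-en-1-yl)hexa-1,3-dien-1-yl]-3,4-dihydro-2H-chromene-6-carboxylic acid | CC1=C(CC/C(C)=C/C=C/[C@@]2(C)CCc3cc(C(=O)O)ccc3O2)C(C)(C)CCC1 | target

**Totals**

Total step count: 7. Longest linear sequence: 6 steps (1, 2, 3, 5, 6, 7).

**Steps most likely to fail**

1. Step 5. The enantiotopic faces of a methyl/primary-alkyl ketone may be discriminated poorly, or uncatalysed background addition may compete, so the enantiomeric purity could be too low. Fallback (resolution instead of induction): setting out from 6 and 9, the same Zr→Zn dienylation is run with racemic ligand to give the racemic alcohol F1. NaH in DMF closes it to the racemic chroman ester F2. Preparative chiral SFC on a polysaccharide carbamate phase separates 13 from its (2S)-enantiomer F3, and the route is rejoined at 13. Partly enriched material from step 5 can be brought to full purity the same way.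

2. Step 6. A single para ester activates the fluoride only moderately, so Meisenheimer addition may be slow and intermolecular attack of the alkoxide on the methyl ester or base-induced decomposition may compete. Fallback (copper-catalysed C–O coupling instead of SNAr): setting out from 8 and 6, an iodide-selective Heck reaction of 8 with commercial methyl 4-bromo-3-iodobenzoate F4 gives methyl 4-bromo-3-(3-oxobutyl)benzoate F5. The step 5 dienylation with 6 gives the bromo alcohol F6. Ullmann-type intramolecular O-arylation (CuI, 3,4,7,8-tetramethyl-1,10-phenanthroline, Cs2CO3, toluene, 110 °C) closes the ring, and the route is rejoined at 13.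

3. Step 1. Enolisation may occur partly towards the methylene group, or elimination may be incomplete, giving internal alkyne or allene contaminants that co-elute with the hydrocarbon product and interfere in step 2. Fallback (carbonyl olefination instead of alkyne carbometalation): setting out from 1, Horner–Wadsworth–Emmons reaction with triethyl phosphonoacetate (NaH, THF) gives ethyl (2E)-3-methyl-5-(2,6,6-trimethylcyclohex-1-en-1-yl)pent-2-enoate F7, with the minor Z isomer removed by chromatography. DIBAL-H reduction gives the allylic alcohol F8, and MnO2 oxidation gives the enal F9. Colvin homologation with lithiated trimethylsilyldiazomethane (THF, −78 °C → rt) gives the enyne, and the route is rejoined at 6, bypassing 3 and 5.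

**Further compounds**

F1 | step 5 | methyl 4-fluoro-3-[(4E,6E)-3-hydroxy-3,7-dimethyl-9-(2,6,6-trimethylcyclohex-1-en-1-yl)nona-4,6-dien-1-yl]benzoate (racemic) | CC1=C(CC/C(C)=C/C=C/C(O)(C)CCc2cc(C(=O)OC)ccc2F)C(C)(C)CCC1
F2 | step 5 | methyl 2-methyl-2-[(1E,3E)-4-methyl-6-(2,6,6-trimethylcyclohex-1-en-1-yl)hexa-1,3-dien-1-yl]-3,4-dihydro-2H-chromene-6-carboxylate (racemic) | CC1=C(CC/C(C)=C/C=C/C2(C)CCc3cc(C(=O)OC)ccc3O2)C(C)(C)CCC1
F3 | step 5 | methyl (2S)-2-methyl-2-[(1E,3E)-4-methyl-6-(2,6,6-trimethylcyclohex-1-en-1-yl)hexa-1,3-dien-1-yl]-3,4-dihydro-2H-chromene-6-carboxylate (separated enantiomer) | CC1=C(CC/C(C)=C/C=C/[C@]2(C)CCc3cc(C(=O)OC)ccc3O2)C(C)(C)CCC1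
F4 | step 6 | methyl 4-bromo-3-iodobenzoate (commercial) | COC(=O)c1ccc(Br)c(I)c1
F5 | step 6 | methyl 4-bromo-3-(3-oxobutyl)benzoate | CC(=O)CCc1cc(C(=O)OC)ccc1Br
F6 | step 6 | methyl 4-bromo-3-[(3R,4E,6E)-3-hydroxy-3,7-dimethyl-9-(2,6,6-trimethylcyclohex-1-en-1-yl)nona-4,6-dien-1-yl]benzoate | CC1=C(CC/C(C)=C/C=C/[C@@](O)(C)CCc2cc(C(=O)OC)ccc2Br)C(C)(C)CCC1
F7 | step 1 | ethyl (2E)-3-methyl-5-(2,6,6-trimethylcyclohex-1-en-1-yl)pent-2-enoate | CC1=C(CC/C(C)=C/C(=O)OCC)C(C)(C)CCC1
F8 | step 1 | (2E)-3-methyl-5-(2,6,6-trimethylcyclohex-1-en-1-yl)pent-2-en-1-ol | CC1=C(CC/C(C)=C/CO)C(C)(C)CCC1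
F9 | step 1 | (2E)-3-methyl-5-(2,6,6-trimethylcyclohex-1-en-1-yl)pent-2-enal | CC1=C(CC/C(C)=C/C=O)C(C)(C)CCC1
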